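The ten-membered ring is numbered as in germacranes (C1=C10 alkene, C4–C5 epoxide). If the epoxide is read as a former alkene, the ring contains a 1,5-diene, C10=C1–C2–C3–C4=C5, whose central C2–C3 σ-bond is the product bond of a [3,3] shift. The ring is therefore closed by an anionic oxy-Cope ring expansion. The precursor is a carvone-derived cyclohexanol that carries the C3=C4 alkenyl group on the carbinol carbon C5 and the C1=C2 vinyl group on the neighbouring quaternary carbon C10 (trans, both equatorial). It breaks C5–C10 and forms C2–C3 through a chair transition state, fixing both ring-E double bonds in one operation. The enolate is trapped as a triflate, reduced, and the allylic alcohol is epoxidised last.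

Key step: step 14

Remark on numbering: the same labels are kept for all intermediates: C1–C10 ring carbons, C11–C13 side chain on C7 with C12 bearing oxygen, C14 on C10, C15 on C4.
Remark on intermediates: metal alkoxides that are only protonated on work-up are not listed as separate compounds; enolates, organometallics and activated esters that react on in the flask are numbered.

Step 1
Reactants: 1 (S)-(+)-carvone
Product: 2 (5S)-5-(3-chloroprop-1-en-2-yl)-2-methylcyclohex-2-en-1-one
Conditions: Ca(OCl)2, CO2 (dry ice), CH2Cl2/H2O, 0 °C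
Reagents that add atoms: calcium hypochlorite, [Ca+2].[O-]Cl.[O-]Cl
Why: Ene-type allylic chlorination by HOCl should attack only the electron-rich 1,1-disubstituted side-chain alkene (the enone alkene is deactivated) and leaves C7 untouched.

Step 2
Reactants: 2 (5S)-5-(3-chloroprop-1-en-2-yl)-2-methylcyclohex-2-en-1-one
Product: 4 (5S)-5-(3-hydroxyprop-1-en-2-yl)-2-methylcyclohex-2-en-1-one, via allylic acetate 3 (not isolated)
Conditions: KOAc, n-Bu4NI (cat.), DMF, 40 °C; then K2CO3 (cat.), MeOH, 0 °C
Reagents that add atoms: potassium acetate, CC(=O)[O-].[K+]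
Why: SN2 displacement of the primary allylic chloride by acetate, followed by methanolysis of the acetate in the same flask, should give the C12 alcohol without touching the enone.

Step 3
Reactants: 4 (5S)-5-(3-hydroxyprop-1-en-2-yl)-2-methylcyclohex-2-en-1-one
Product: 5 (5S)-5-[3-(tert-butyldimethylsilyloxy)prop-1-en-2-yl]-2-methylcyclohex-2-en-1-one
Conditions: TBSCl, imidazole, DMF, 0 °C
Reagents that add atoms: tert-butyldimethylsilyl chloride, CC(C)(C)[Si](C)(C)Cl
Why: Standard silylation of the primary alcohol gives a C12 protecting group that survives organometallic, Lewis-acidic and basic steps and can later be removed selectively beside a TBDPS ether.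

Step 4
Reactants: 5 (5S)-5-[3-(tert-butyldimethylsilyloxy)prop-1-en-2-yl]-2-methylcyclohex-2-en-1-one
Product: 6 (1R,5S)-5-[3-(tert-butyldimethylsilyloxy)prop-1-en-2-yl]-1-ethenyl-2-methylcyclohex-2-en-1-ol (OH cis to the side chain)
Conditions: vinylmagnesium bromide, THF, −78 °C to 0 °C
Reagents that add atoms: vinylmagnesium bromide, C=C[Mg]Br
Why: Grignard 1,2-addition to the enone should occur by axial attack anti to the pseudo-equatorial C7 side chain, so the C5 hydroxyl ends up cis to the side chain and the vinyl group trans.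

Step 5
Reactants: 6 (1R,5S)-5-[3-(tert-butyldimethylsilyloxy)prop-1-en-2-yl]-1-ethenyl-2-methylcyclohex-2-en-1-ol
Product: 7 (1R,5S)-5-[3-(tert-butyldimethylsilyloxy)prop-1-en-2-yl]-1-ethenyl-2-(hydroxymethyl)cyclohex-2-en-1-ol
Conditions: SeO2 (cat.), t-BuOOH, CH2Cl2, 0 °C to rt
Reagents that add atoms: tert-butyl hydroperoxide (oxygen delivered through catalytic SeO2), CC(C)(C)OO
Why: Riley allylic oxidation (ene reaction, then [2,3] shift) should hydroxylate C14, the only C–H-bearing allylic position at the more substituted end of the trisubstituted ring alkene, while the side-chain alkene is deactivated by its allylic silyloxy group.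

Step 6
Reactants: 7 (1R,5S)-5-[3-(tert-butyldimethylsilyloxy)prop-1-en-2-yl]-1-ethenyl-2-(hydroxymethyl)cyclohex-2-en-1-ol
Product: 8 the C9–C10 epoxide of 7 (oxirane oxygen, tertiary OH and C7 side chain all cis)
Conditions: VO(acac)2 (cat.), t-BuOOH, CH2Cl2, 0 °C
Reagents that add atoms: tert-butyl hydroperoxide, CC(C)(C)OO
Why: Vanadium-catalysed hydroxyl-directed epoxidation should deliver oxygen to the trisubstituted ring alkene on the face of the tertiary allylic OH, which sets the C9–O bond cis to the C7 side chain; the vinyl and side-chain alkenes react far more slowly.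

Step 7
Reactants: 8 the C9–C10 epoxide of 7
Product: 9 2-ethenyl-3-hydroxy-2-(hydroxymethyl)-5-[3-(tert-butyldimethylsilyloxy)prop-1-en-2-yl]cyclohexan-1-one (C9–OH, C14 and the C7 side chain cis; vinyl trans to them)
Conditions: BF3·OEt2, CH2Cl2, −78 °C
Reagents that add atoms: none
Why: Semipinacol rearrangement of the 2,3-epoxy tertiary alcohol: the oxirane opens at the tertiary carbon C10 while the vinyl group on C5, antiperiplanar to the breaking C10–O bond, shifts with inversion at C10 (π-assisted and leaving a tertiary oxocarbenium, so expected to outrun a hydride shift from C14), which creates the quaternary centre with vinyl trans and C14 cis to the C9 hydroxyl.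

Step 8
Reactants: 9 the keto diol
Product: 10 acetonide of 9 (cis-fused 2,2-dimethyl-1,3-dioxane across O9 and O14)
Conditions: 2,2-dimethoxypropane, PPTS (cat.), acetone, rt
Reagents that add atoms: 2,2-dimethoxypropane, COC(C)(C)OC
Why: Acetal exchange on the cis-1,3-diol protects C9–OH and C14–OH together and locks the chair in which C14 is axial and the vinyl group equatorial.

Step 9
Reactants: 10 the acetonide ketone
Product: 12 enol triflate of 10 (C5(OTf)=C6), via potassium enolate 11 (not isolated)
Conditions: KN(SiMe3)2, THF, −78 °C; then PhNTf2, −78 °C to 0 °C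
Reagents that add atoms: N-phenylbis(trifluoromethanesulfonimide), O=S(=O)(N(c1ccccc1)S(=O)(=O)C(F)(F)F)C(F)(F)F
Why: Only C6 carries α-hydrogens (C10 is quaternary), so enolisation is regiospecific and O-triflation gives a single enol triflate.

Step 10
Reactants: 13 2-bromoprop-2-en-1-ol
Product: 14 (2-bromoprop-2-en-1-yloxy)(tert-butyl)diphenylsilane
Conditions: TBDPSCl, imidazole, CH2Cl2, rt
Reagents that add atoms: tert-butyldiphenylsilyl chloride, CC(C)(C)[Si](Cl)(c1ccccc1)c1ccccc1
Why: Standard silylation gives the C3–C4–C15 building block with a robust, bulky silyl ether.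

Step 11
Reactants: 12 the enol triflate; 14 (2-bromoprop-2-en-1-yloxy)(tert-butyl)diphenylsilane
Product: 17 the 2-substituted 1,3-diene (C5 bears the 3-(tert-butyldiphenylsilyloxy)prop-1-en-2-yl group, C5=C6), via alkenyllithium 15 (not isolated), via alkenylzinc chloride 16 (not isolated)
Conditions: 14, t-BuLi, Et2O, −78 °C; ZnCl2, THF, −78 °C to rt; then 12, Pd(PPh3)4 (cat.), THF, 40 °C
Reagents that add atoms: none
Why: Bromine–lithium exchange, transmetalation to zinc and Negishi coupling with the enol triflate (zerovalent palladium) join two sp2 carbons next to the quaternary centre without stereochemical consequence.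

Step 12
Reactants: 17 the diene
Product: 18 the C5–C6 epoxide of 17 (oxirane trans to C14, cis to the C10 vinyl group)
Conditions: mCPBA, NaHCO3, CH2Cl2, 0 °C
Reagents that add atoms: 3-chloroperoxybenzoic acid, OOC(=O)c1cccc(Cl)c1
Why: Prilezhaev epoxidation should take the most electron-rich, trisubstituted ring alkene from the face opposite the pseudo-axial C14 methylene of the cis-fused dioxane, which places the C5–O bond trans to C14 and the C4 alkenyl group cis to it.

Step 13
Reactants: 18 the vinyl epoxide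
Product: 19 the tertiary alcohol (C5–OH axial and trans to C14; C5 alkenyl group and C10 vinyl group trans and both equatorial)
Conditions: LiEt3BH, THF, 0 °C
Reagents that add atoms: none
Why: SN2 hydride opening at the less hindered, non-allylic carbon C6 (trans-diaxial opening) leaves the C5–O bond untouched, so the configuration set in step 12 becomes the tertiary allylic alcohol needed for the rearrangement.

Step 14
Reactants: 19 the trans-1,2-dialkenylcyclohexanol
Product: 22 the ten-membered enol triflate (C1=C10 with C9 trans to C2; C4=C5 with C3 trans to C6; OTf on C5), via potassium alkoxide 20 (not isolated), via ring-expanded potassium enolate 21 (not isolated)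
Conditions: KH, 18-crown-6, THF, 0 °C to rt; then PhNTf2, −78 °C to 0 °C
Reagents that add atoms: N-phenylbis(trifluoromethanesulfonimide), O=S(=O)(N(c1ccccc1)S(=O)(=O)C(F)(F)F)C(F)(F)F
Why: The naked potassium alkoxide 20 undergoes an anionic oxy-Cope ([3,3]-sigmatropic) rearrangement in which the C5–C10 σ-bond of the cyclohexane breaks while the termini of the two alkenyl groups join as C2–C3, and the enolate 21 is O-triflated in the same flask. The closest known reaction type is the anionic oxy-Cope ring expansion of trans-1,2-divinylcyclohexanols to cyclodec-5-enones with enolate trapping. The ten-membered carbocycle is closed by this pericyclic four-atom ring expansion of the six-membered ring, not by an end-to-end cyclisation, so no high dilution is needed. No new sp3 stereocentre arises; the ring-E geometry of C1=C10 and of the C4=C5 enolate (hence of the later trans-epoxide) is fixed by the chair transition state in which both alkenyl groups, C6 and C9 are equatorial. The step needs the [3,3] shift to outrun heterolytic fragmentation and needs a single enolate geometry; the trans-diequatorial alkenyl groups with axial alkoxide installed in steps 7, 12 and 13, and the cis-fused acetonide that holds this chair, should secure both. C7 and C9 are not touched.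

Step 15
Reactants: 22 the ten-membered enol triflate
Product: 23 the ten-membered diene (H on C5; C9/C14 acetonide, C12–OTBS, C15–OTBDPS)
Conditions: Pd(OAc)2 (cat.), PPh3, HCO2H, n-Bu3N, DMF, 50 °C
Reagents that add atoms: none
Why: Palladium-catalysed formate reduction of the enol triflate (oxidative addition, formate decarboxylation, reductive elimination) should replace OTf by H with retention of the double-bond geometry.

Step 16
Reactants: 23 the ten-membered diene
Product: 25 the C12 acetate, via C12 alcohol 24 (not isolated)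
Conditions: HF·pyridine, pyridine, THF, 0 °C; then Ac2O, DMAP, rt
Reagents that add atoms: acetic anhydride, CC(=O)OC(C)=O
Why: Buffered HF·pyridine should cleave the primary TBS ether much faster than the primary TBDPS ether and leave the acetonide, and the freed C12 alcohol is acetylated in the same flask.

Step 17
Reactants: 25 the C12 acetate
Product: 26 the C9,C14-diol
Conditions: PPTS, MeOH, rt
Reagents that add atoms: none
Why: Buffered acid-catalysed transketalisation removes the acetonide under conditions mild enough for the silyl ether, the allylic acetate and the 1,5-diene.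

Step 18
Reactants: 27 (4R)-4-benzyl-3-propanoyl-1,3-oxazolidin-2-one; 28 acetaldehyde
Product: 30 (4R)-4-benzyl-3-[(2R,3S)-3-hydroxy-2-methylbutanoyl]-1,3-oxazolidin-2-one, via boron enolate 29 (not isolated)
Conditions: n-Bu2BOTf, i-Pr2NEt, CH2Cl2, −78 °C to 0 °C; then 28, −78 °C; H2O2, pH 7 buffer, MeOH
Reagents that add atoms: none
Why: Evans syn-aldol reaction: the Z-boron enolate reacts through a Zimmerman–Traxler chair on the face away from the benzyl group of the (R)-auxiliary, which should set (2R,3S).

Step 19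
Reactants: 30 the aldol adduct
Product: 31 (4R)-4-benzyl-3-[(2R,3S)-2-methyl-3-(triethylsilyloxy)butanoyl]-1,3-oxazolidin-2-one
Conditions: TESCl, imidazole, DMF, 0 °C
Reagents that add atoms: chlorotriethylsilane, CC[Si](Cl)(CC)CC
Why: Silylation blocks the β-hydroxyl so that the acid cannot acylate itself in step 21.

Step 20
Reactants: 31 the TES ether
Product: 32 (2R,3S)-2-methyl-3-(triethylsilyloxy)butanoic acid
Conditions: LiOH, H2O2, THF/H2O, 0 °C; Na2SO3; then aq. HCl to pH 3
Reagents that add atoms: lithium hydroperoxide (from LiOH and H2O2), [Li+].[O-]O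
Why: Hydroperoxide attacks the exocyclic imide carbonyl selectively, which releases the acid without epimerisation and returns the auxiliary.

Step 21
Reactants: 26 the C9,C14-diol; 32 (2R,3S)-2-methyl-3-(triethylsilyloxy)butanoic acid
Product: 34 the C14 ester (C9–OH free), via mixed anhydride 33 (not isolated)
Conditions: 32, 2,4,6-trichlorobenzoyl chloride, Et3N, THF, 0 °C; then 26, DMAP, toluene, 0 °C
Reagents that add atoms: none
Why: Yamaguchi esterification: the mixed anhydride should acylate the unhindered primary allylic C14 hydroxyl in preference to the secondary C9 hydroxyl next to the trisubstituted alkene.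

Step 22
Reactants: 34 the C14 ester
Product: 35 the C9 senecioate (3-methylbut-2-enoate)
Conditions: 3-methylbut-2-enoyl chloride, pyridine, DMAP (cat.), CH2Cl2, 0 °C
Reagents that add atoms: 3-methylbut-2-enoyl chloride, CC(C)=CC(=O)Cl
Why: DMAP-catalysed acylation of the remaining secondary alcohol proceeds with retention at C9, and pyridine as the only base limits deconjugation of the senecioyl group.

Step 23
Reactants: 35 the C9 senecioate
Product: 36 the allylic alcohol (C15–OH and C3'–OH free)
Conditions: HF·pyridine, pyridine, THF, 0 °C to rt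
Reagents that add atoms: none
Why: Fluoride cleaves both silyl ethers while the three esters are untouched, and it is done before the acid-sensitive epoxide exists.

Step 24
Reactants: 36 the allylic alcohol
Product: 37 CNP0227102.1, (1(10)E,4S,5R,7S,9R)-12-acetoxy-4,5-epoxy-15-hydroxy-9-(3-methylbut-2-enoyloxy)germacra-1(10),11(13)-dien-14-yl (2R,3S)-3-hydroxy-2-methylbutanoate
Conditions: Ti(OiPr)4, L-(+)-diisopropyl tartrate, t-BuOOH, 4 Å MS, CH2Cl2, −20 °C
Reagents that add atoms: tert-butyl hydroperoxide, CC(C)(C)OO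
Why: Katsuki–Sharpless asymmetric epoxidation: the titanium/L-(+)-tartrate catalyst epoxidises only the C4=C5 alkene of the primary allylic alcohol and should deliver oxygen to the enantioface that gives (4S,5R), syn addition to the ring-E alkene keeping C3 and C6 trans on the oxirane.

Compound list
1 | (S)-(+)-carvone, (5S)-2-methyl-5-(prop-1-en-2-yl)cyclohex-2-en-1-one | C=C(C)[C@H]1CC=C(C)C(=O)C1 | starting material
2 | (5S)-5-(3-chloroprop-1-en-2-yl)-2-methylcyclohex-2-en-1-one | C=C(CCl)[C@H]1CC=C(C)C(=O)C1 | intermediate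
3 | 2-[(1S)-4-methyl-5-oxocyclohex-3-en-1-yl]prop-2-en-1-yl acetate | C=C(COC(C)=O)[C@H]1CC=C(C)C(=O)C1 | intermediate (not isolated)
4 | (5S)-5-(3-hydroxyprop-1-en-2-yl)-2-methylcyclohex-2-en-1-one | C=C(CO)[C@H]1CC=C(C)C(=O)C1 | intermediate
5 | (5S)-5-[3-(tert-butyldimethylsilyloxy)prop-1-en-2-yl]-2-methylcyclohex-2-en-1-one | C=C(CO[Si](C)(C)C(C)(C)C)[C@H]1CC=C(C)C(=O)C1 | intermediate
6 | (1R,5S)-5-[3-(tert-butyldimethylsilyloxy)prop-1-en-2-yl]-1-ethenyl-2-methylcyclohex-2-en-1-ol | C=C(CO[Si](C)(C)C(C)(C)C)[C@H]1CC=C(C)[C@](O)(C=C)C1 | intermediate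
7 | (1R,5S)-5-[3-(tert-butyldimethylsilyloxy)prop-1-en-2-yl]-1-ethenyl-2-(hydroxymethyl)cyclohex-2-en-1-ol | C=C(CO[Si](C)(C)C(C)(C)C)[C@H]1CC=C(CO)[C@](O)(C=C)C1 | intermediate
8 | C9–C10 epoxide of 7, oxirane cis to the tertiary OH and the side chain | C=C(CO[Si](C)(C)C(C)(C)C)[C@H]1C[C@H]2O[C@@]2(CO)[C@](O)(C=C)C1 | intermediate
9 | 2-ethenyl-3-hydroxy-2-(hydroxymethyl)-5-[3-(tert-butyldimethylsilyloxy)prop-1-en-2-yl]cyclohexan-1-one, 3-OH/2-CH2OH/5-side chain cis, 2-ethenyl trans | C=C(CO[Si](C)(C)C(C)(C)C)[C@H]1C[C@@H](O)[C@@](C=C)(CO)C(=O)C1 | intermediate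
10 | acetonide of 9, cis-fused 2,2-dimethyl-1,3-dioxane across O9 and O14 | C=C(CO[Si](C)(C)C(C)(C)C)[C@H]1C[C@H]2OC(C)(C)OC[C@@]2(C=C)C(=O)C1 | intermediate
11 | potassium enolate of 10 (C5=C6) | C=C(CO[Si](C)(C)C(C)(C)C)[C@H]1C[C@H]2OC(C)(C)OC[C@@]2(C=C)C([O-])=C1.[K+] | intermediate (not isolated)
12 | enol triflate of 10 (C5(OTf)=C6) | C=C(CO[Si](C)(C)C(C)(C)C)[C@H]1C[C@H]2OC(C)(C)OC[C@@]2(C=C)C(OS(=O)(=O)C(F)(F)F)=C1 | intermediate
13 | 2-bromoprop-2-en-1-ol | C=C(Br)CO | starting material
14 | (2-bromoprop-2-en-1-yloxy)(tert-butyl)diphenylsilane | C=C(Br)CO[Si](c1ccccc1)(c1ccccc1)C(C)(C)C | intermediate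
15 | [3-(tert-butyldiphenylsilyloxy)prop-1-en-2-yl]lithium | [Li]C(=C)CO[Si](c1ccccc1)(c1ccccc1)C(C)(C)C | intermediate (not isolated)
16 | [3-(tert-butyldiphenylsilyloxy)prop-1-en-2-yl]zinc chloride | Cl[Zn]C(=C)CO[Si](c1ccccc1)(c1ccccc1)C(C)(C)C | intermediate (not isolated)
17 | diene: C5 of the cyclohexene carries the 3-(tert-butyldiphenylsilyloxy)prop-1-en-2-yl group, C5=C6 | C=C(CO[Si](C)(C)C(C)(C)C)[C@H]1C[C@H]2OC(C)(C)OC[C@@]2(C=C)C(C(=C)CO[Si](c3ccccc3)(c3ccccc3)C(C)(C)C)=C1 | intermediate
18 | C5–C6 epoxide of 17, oxirane trans to C14 and cis to the C10 vinyl group | C=C(CO[Si](C)(C)C(C)(C)C)[C@H]1C[C@H]2OC(C)(C)OC[C@@]2(C=C)[C@]3(C(=C)CO[Si](c4ccccc4)(c4ccccc4)C(C)(C)C)O[C@@H]31 | intermediate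
19 | tertiary alcohol: C5–OH trans to C14, C5 alkenyl group trans to the C10 vinyl group | C=C(CO[Si](C)(C)C(C)(C)C)[C@H]1C[C@H]2OC(C)(C)OC[C@@]2(C=C)[C@@](O)(C(=C)CO[Si](c3ccccc3)(c3ccccc3)C(C)(C)C)C1 | intermediate
20 | potassium alkoxide of 19 | C=C(CO[Si](C)(C)C(C)(C)C)[C@H]1C[C@H]2OC(C)(C)OC[C@@]2(C=C)[C@@]([O-])(C(=C)CO[Si](c3ccccc3)(c3ccccc3)C(C)(C)C)C1.[K+] | intermediate (not isolated)
21 | ring-expanded potassium enolate, ten-membered ring, C1=C10 and C4=C5 both ring-E | C=C(CO[Si](C)(C)C(C)(C)C)[C@H]1C[C@H]2OC(C)(C)OC/C2=C\CC/C(CO[Si](c3ccccc3)(c3ccccc3)C(C)(C)C)=C([O-])/C1.[K+] | intermediate (not isolated)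
22 | ten-membered enol triflate (OTf on C5; C9 trans to C2, C3 trans to C6) | C=C(CO[Si](C)(C)C(C)(C)C)[C@H]1C[C@H]2OC(C)(C)OC/C2=C\CC/C(CO[Si](c3ccccc3)(c3ccccc3)C(C)(C)C)=C(OS(=O)(=O)C(F)(F)F)/C1 | intermediate
23 | ten-membered 1(10),4-diene with C9/C14 acetonide, C12–OTBS, C15–OTBDPS | C=C(CO[Si](C)(C)C(C)(C)C)[C@H]1C[C@H]2OC(C)(C)OC/C2=C\CC/C(CO[Si](c3ccccc3)(c3ccccc3)C(C)(C)C)=C/C1 | intermediate
24 | C12 alcohol of 23 | C=C(CO)[C@H]1C[C@H]2OC(C)(C)OC/C2=C\CC/C(CO[Si](c3ccccc3)(c3ccccc3)C(C)(C)C)=C/C1 | intermediate (not isolated)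
25 | C12 acetate with C9/C14 acetonide and C15–OTBDPS | C=C(COC(C)=O)[C@H]1C[C@H]2OC(C)(C)OC/C2=C\CC/C(CO[Si](c3ccccc3)(c3ccccc3)C(C)(C)C)=C/C1 | intermediate
26 | C9,C14-diol with C12–OAc and C15–OTBDPS | C=C(COC(C)=O)[C@H]1C[C@@H](O)/C(CO)=C/CC/C(CO[Si](c2ccccc2)(c2ccccc2)C(C)(C)C)=C/C1 | intermediate
27 | (4R)-4-benzyl-3-propanoyl-1,3-oxazolidin-2-one | O=C1OC[C@@H](Cc2ccccc2)N1C(=O)CC | starting material
28 | acetaldehyde | CC=O | starting material
29 | (Z)-di-n-butylboron enolate of 27 | C/C=C(\OB(CCCC)CCCC)N1C(=O)OC[C@H]1Cc1ccccc1 | intermediate (not isolated)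
30 | (4R)-4-benzyl-3-[(2R,3S)-3-hydroxy-2-methylbutanoyl]-1,3-oxazolidin-2-one | O=C1OC[C@@H](Cc2ccccc2)N1C(=O)[C@H](C)[C@H](C)O | intermediate
31 | (4R)-4-benzyl-3-[(2R,3S)-2-methyl-3-(triethylsilyloxy)butanoyl]-1,3-oxazolidin-2-one | O=C1OC[C@@H](Cc2ccccc2)N1C(=O)[C@H](C)[C@H](C)O[Si](CC)(CC)CC | intermediate
32 | (2R,3S)-2-methyl-3-(triethylsilyloxy)butanoic acid | OC(=O)[C@H](C)[C@H](C)O[Si](CC)(CC)CC | intermediate
33 | mixed anhydride of 32 with 2,4,6-trichlorobenzoic acid | O=C(OC(=O)[C@H](C)[C@H](C)O[Si](CC)(CC)CC)c1c(Cl)cc(Cl)cc1Cl | intermediate (not isolated)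
34 | C14 ester of 26 with 32, C9–OH free | C=C(COC(C)=O)[C@H]1C[C@@H](O)/C(COC(=O)[C@H](C)[C@H](C)O[Si](CC)(CC)CC)=C/CC/C(CO[Si](c2ccccc2)(c2ccccc2)C(C)(C)C)=C/C1 | intermediate
35 | C9 senecioate of 34 | C=C(COC(C)=O)[C@H]1C[C@@H](OC(=O)C=C(C)C)/C(COC(=O)[C@H](C)[C@H](C)O[Si](CC)(CC)CC)=C/CC/C(CO[Si](c2ccccc2)(c2ccccc2)C(C)(C)C)=C/C1 | intermediate
36 | desilylated triester, C15 allylic alcohol and C3' alcohol free | C=C(COC(C)=O)[C@H]1C[C@@H](OC(=O)C=C(C)C)/C(COC(=O)[C@H](C)[C@H](C)O)=C/CC/C(CO)=C/C1 | intermediate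
37 | CNP0227102.1 | C=C(COC(C)=O)[C@H]1C[C@@H](OC(=O)C=C(C)C)/C(COC(=O)[C@H](C)[C@H](C)O)=C/CC[C@@]2(CO)O[C@@H]2C1 | target

Total step count: 24. Longest linear sequence: 20 steps (steps 1–9, 11–17, 21–24).

Steps most likely to fail

Step 14 (key step). The alkoxide may fragment heterolytically at C5–C10 (retro-allylation), or the silyl group may migrate from O15 to the alkoxide, before the [3,3] shift takes place; the hindered enolate may also be triflated incompletely. The fallback is the neutral variant. It sets out from 19, which is silylated (Me3SiOTf, 2,6-lutidine) to the trimethylsilyl ether F4. Heating F4 in a sealed tube (o-dichlorobenzene, about 200 °C) should bring about the siloxy-Cope ring expansion through the same chair to the ten-membered trimethylsilyl enol ether F5. MeLi in THF then releases the lithium enolate F6 regiospecifically, and PhNTf2 converts it into enol triflate 22, where the route is rejoined.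

Step 5. The selenium reagent may attack the side-chain alkene in a competing ene reaction, the tertiary bis-allylic alcohol may ionise, or the new primary alcohol may be over-oxidised to the enal. The fallback introduces the C14 oxygen by epoxide chemistry and sets out from 6. Hydroxyl-directed epoxidation (VO(acac)2, t-BuOOH) gives the epoxy alcohol F1. Diethylaluminium 2,2,6,6-tetramethylpiperidide, Et2Al(TMP), removes a methyl proton and opens the oxirane to the exocyclic-methylene diol F2. A second directed epoxidation gives the spiro-epoxide F3 with oxygen on the face of the two hydroxyls. BF3·OEt2 at −78 °C then triggers the semipinacol vinyl shift to C10, the former epoxide oxygen becomes the C14 hydroxyl, and keto diol 9 is reached directly.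

Step 24. Facial selectivity may be poor if the reactive conformer of the mobile ten-membered ring exposes the face opposite to the one the tartrate catalyst requires (mismatched case). The fallback delivers the oxygen anti to an electrophile that takes the exposed face, and sets out from 35. NBS in aqueous THF should give the bromohydrin F7 (Br on C5 from the exposed face, OH on the tertiary carbon C4 anti to it). Cs2CO3 in MeCN closes F7 with inversion at C5 to the bis-silyl epoxide F8, which then carries its oxygen on the face opposite to direct electrophilic attack. Buffered fluoride (n-Bu4NF, AcOH, THF) removes both silyl groups and gives 37.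

Further compounds
F1 | step 5 | C9–C10 epoxide of 6 (C14 still methyl), oxirane cis to the tertiary OH | C=C(CO[Si](C)(C)C(C)(C)C)[C@H]1C[C@H]2O[C@@]2(C)[C@](O)(C=C)C1
F2 | step 5 | exocyclic-methylene diol (C10=C14H2, C9–OH and C5–OH cis) | C=C(CO[Si](C)(C)C(C)(C)C)[C@H]1C[C@@H](O)C(=C)[C@](O)(C=C)C1
F3 | step 5 | spiro-epoxide diol (C10–C14 oxirane, oxygen on the face of both hydroxyls) | C=C(CO[Si](C)(C)C(C)(C)C)[C@H]1C[C@@H](O)[C@]2(CO2)[C@](O)(C=C)C1
F4 | step 14 | trimethylsilyl ether of 19 | C=C(CO[Si](C)(C)C(C)(C)C)[C@H]1C[C@H]2OC(C)(C)OC[C@@]2(C=C)[C@@](O[Si](C)(C)C)(C(=C)CO[Si](c3ccccc3)(c3ccccc3)C(C)(C)C)C1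
F5 | step 14 | ten-membered trimethylsilyl enol ether | C=C(CO[Si](C)(C)C(C)(C)C)[C@H]1C[C@H]2OC(C)(C)OC/C2=C\CC/C(CO[Si](c3ccccc3)(c3ccccc3)C(C)(C)C)=C(O[Si](C)(C)C)/C1
F6 | step 14 | ten-membered lithium enolate | C=C(CO[Si](C)(C)C(C)(C)C)[C@H]1C[C@H]2OC(C)(C)OC/C2=C\CC/C(CO[Si](c3ccccc3)(c3ccccc3)C(C)(C)C)=C([O-])/C1.[Li+]
F7 | step 24 | bromohydrin of 35 (C4–OH, C5–Br, anti) | C=C(COC(C)=O)[C@H]1C[C@@H](OC(=O)C=C(C)C)/C(COC(=O)[C@H](C)[C@H](C)O[Si](CC)(CC)CC)=C/CC[C@@](CO[Si](c2ccccc2)(c2ccccc2)C(C)(C)C)(O)[C@@H](Br)C1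
F8 | step 24 | bis-silyl ether of 37 (4S,5R-epoxide, C15–OTBDPS, C3'–OTES) | C=C(COC(C)=O)[C@H]1C[C@@H](OC(=O)C=C(C)C)/C(COC(=O)[C@H](C)[C@H](C)O[Si](CC)(CC)CC)=C/CC[C@@]2(CO[Si](c3ccccc3)(c3ccccc3)C(C)(C)C)O[C@@H]2C1
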